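Ring C of the flavanone (O1, C2, C3, C4, C4a, C8a) is a 2,3-dihydro-4-pyranone in which the C4 carbonyl is linked through the C4a=C8a bond of ring A to O1. It is therefore cut at C2–C3 and O1–C8a into the complete, benzyl-protected 3'-(apigenin-6-yl)benzaldehyde and the silyl enol ether of a 2-fluoro-4,6-bis(benzyloxy)acetophenone, an aromatic 1-fluoro-3-silyloxydiene. In one flask a catalyst-controlled Mukaiyama aldol forms C2–C3 and sets (S)-C2, and fluoride then releases the alkoxide, which displaces the ortho fluoride to form O1–C8a. Hydrogenolysis of six benzyl ethers gives the target.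

Key step: step 9

Remark 1: the biaryl axis (three ortho substituents) is taken as configurationally labile, since the target notation defines no axial descriptor; rotamers of protected intermediates are carried as mixtures.
Remark 2: the (S,S)-bisphosphoramide, N,N'-dimethyl-N,N'-bis[(S)-3,5-dimethyl-4-oxido-3,5-dihydro-4H-dinaphtho[2,1-d:1',2'-f][1,3,2]diazaphosphepin-4-yl]pentane-1,5-diamine, is specified on the assumption that its (R,R)-antipode directs silyl enol ethers to the Re face of aromatic aldehydes; (S)-C2 requires Si-face attack.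

Step 1
Reactants: 1 apigenin
Product: 2 7,4'-di-O-benzylapigenin
Conditions: BnBr (2.1 equiv), K2CO3, DMF, 25 °C
Reagents that add atoms: benzyl bromide BrCc1ccccc1
Why: Williamson ether synthesis takes the free, acidic 7-OH and 4'-OH, while the 5-OH, hydrogen-bonded to the C4 carbonyl, should stay free.

Step 2
Reactants: 2 7,4'-di-O-benzylapigenin
Product: 3 6-iodo-7,4'-di-O-benzylapigenin
Conditions: BnMe3N·ICl2 (1.1 equiv), CaCO3, CH2Cl2/MeOH, 25 °C
Reagents that add atoms: benzyltrimethylammonium dichloroiodate C[N+](C)(C)Cc1ccccc1.Cl[I-]Cl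
Why: Electrophilic aromatic iodination of the phloroglucinol-type ring, expected at C6 (ortho to the free 5-OH) rather than C8, which is the site when the 5-oxygen is alkylated.

Step 3
Reactants: 3 6-iodo-7,4'-di-O-benzylapigenin
Product: 4 6-iodo-5,7,4'-tri-O-benzylapigenin
Conditions: BnBr (3 equiv), K2CO3, DMF, 80 °C
Reagents that add atoms: benzyl bromide BrCc1ccccc1
Why: Williamson ether synthesis under forcing conditions overcomes the chelation of the 5-OH and removes the last acidic proton before the Lewis acid and fluoride stages.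

Step 4
Reactants: 5 4-(benzyloxy)-3-bromobenzaldehyde
Product: 6 4-(benzyloxy)-3-(pinacolatoboryl)benzaldehyde
Conditions: B2pin2, Pd(dppf)Cl2 (3 mol %), KOAc, 1,4-dioxane, 85 °C
Reagents that add atoms: bis(pinacolato)diboron CC1(C)OB(OC1(C)C)B1OC(C)(C)C(C)(C)O1
Why: Miyaura borylation of an aryl bromide; the weak base KOAc should spare the aldehyde and suppress homocoupling.

Step 5
Reactants: 4 6-iodo-5,7,4'-tri-O-benzylapigenin; 6 4-(benzyloxy)-3-(pinacolatoboryl)benzaldehyde
Product: 7 tetra-O-benzyl biaryl aldehyde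
Conditions: Pd(OAc)2 (5 mol %), SPhos (10 mol %), K3PO4, toluene/H2O, 90 °C
Reagents that add atoms: none
Why: Suzuki–Miyaura coupling with a bulky, electron-rich dialkylbiarylphosphine, chosen because the iodide is flanked by two benzyloxy groups and the biaryl carries three ortho substituents.

Step 6
Reactants: 8 5-fluororesorcinol
Product: 9 1-(2-fluoro-4,6-dihydroxyphenyl)ethan-1-one
Conditions: AcOH, ZnCl2, 140 °C
Reagents that add atoms: acetic acid CC(=O)O
Why: Nencki reaction (Friedel–Crafts acylation of a phenol), expected at C4, ortho to one hydroxyl and para to the other as with resorcinol and orcinol, which places the acetyl group next to fluorine.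

Step 7
Reactants: 9 1-(2-fluoro-4,6-dihydroxyphenyl)ethan-1-one
Product: 10 1-[2,4-bis(benzyloxy)-6-fluorophenyl]ethan-1-one
Conditions: BnBr (2.5 equiv), K2CO3, DMF, 70 °C
Reagents that add atoms: benzyl bromide BrCc1ccccc1
Why: Williamson ether synthesis of both phenols, the chelated ortho-hydroxyl included at this temperature; the electron-rich C–F bond should not react with phenoxide.

Step 8
Reactants: 10 1-[2,4-bis(benzyloxy)-6-fluorophenyl]ethan-1-one
Product: 11 trimethylsilyl enol ether of 10
Conditions: TMSOTf, Et3N, CH2Cl2, 0 °C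
Reagents that add atoms: trimethylsilyl trifluoromethanesulfonate C[Si](C)(C)OS(=O)(=O)C(F)(F)F
Why: Soft enolisation and O-silylation of a methyl ketone with a single enolisable position gives the terminal silyl enol ether.

Step 9
Reactants: 7 tetra-O-benzyl biaryl aldehyde; 11 trimethylsilyl enol ether of 10
Product: 14 (2S)-hexa-O-benzyl flavanone, via trichlorosilyl aldolate 12 (not isolated), via caesium aldolate 13 (not isolated)
Conditions: 11 (1.3 equiv), SiCl4 (1.5 equiv), (S,S)-bisphosphoramide of remark 2 (10 mol %), i-Pr2NEt (0.2 equiv), CH2Cl2, −78 °C; then CsF (12 equiv), 18-crown-6, DMF, −78 to 0 °C; pH 7 phosphate buffer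
Reagents that add atoms: none
Why: Proposed new method: the phosphoramide-bound trichlorosilyl cation activates aldehyde 7 and shields its Re face, so enol ether 11 adds to the Si face through an open transition state, forming C2–C3 and the (S)-trichlorosilyl aldolate 12; CsF then removes silicon as hexafluorosilicate, and the free alkoxide 13 attacks C8a, ortho to the C4 ketone, with loss of fluoride to form O1–C8a. The closest known reaction types are the enantioselective SiCl4/phosphoramide Mukaiyama aldol of methyl ketone silyl enol ethers with aromatic aldehydes, the intramolecular SNAr of alkoxides on ortho-fluoroaryl ketones, and the stepwise (aldol, then cyclisation) hetero-Diels–Alder reaction of 1-alkoxy-3-silyloxydienes with aldehydes, of which this is the aromatic counterpart; their union in one flask to a flavanone is the new element. Ring C closes by addition–elimination, formally a 6-endo-trig oxa-Michael addition to the vinylogous acyl fluoride C4(=O)–C4a=C8a–F followed by loss of fluoride. C2 is set by the catalyst alone, there being no other stereocentre and the remote biaryl axis being labile, and it is not touched in the ring closure because the C2–O bond stays intact. The step needs cyclisation of 13 to outrun its retro-aldol cleavage and the base-induced opening of 14 to the chalcone, which the ortho-acyl activation of the C–F bond, the six-membered transition state, the low temperature and the neutral quench are meant to secure; the hindered flavone carbonyl, flanked by a peri benzyloxy group, should compete only weakly with the aldehyde for the bulky silicon centre.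

Step 10
Reactants: 14 (2S)-hexa-O-benzyl flavanone
Product: 15 target biflavonoid
Conditions: H2 (1 atm), Pd/C (10 wt %), THF/MeOH, 25 °C
Reagents that add atoms: none
Why: Catalytic hydrogenolysis of six aryl benzyl ethers under neutral conditions avoids the base-induced flavanone–chalcone equilibrium and so should leave (S)-C2 intact; it is stopped at the uptake for six benzyl groups to spare the benzylic C2–O1 bond and the flavone C2=C3 bond.

Compound list
1 | apigenin, 5,7-dihydroxy-2-(4-hydroxyphenyl)-4H-chromen-4-one | O=c1cc(-c2ccc(O)cc2)oc2cc(O)cc(O)c12 | starting material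
2 | 7,4'-di-O-benzylapigenin, 7-(benzyloxy)-2-[4-(benzyloxy)phenyl]-5-hydroxy-4H-chromen-4-one | O=c1cc(-c2ccc(OCc3ccccc3)cc2)oc2cc(OCc3ccccc3)cc(O)c12 | intermediate
3 | 6-iodo-7,4'-di-O-benzylapigenin, 7-(benzyloxy)-2-[4-(benzyloxy)phenyl]-5-hydroxy-6-iodo-4H-chromen-4-one | O=c1cc(-c2ccc(OCc3ccccc3)cc2)oc2cc(OCc3ccccc3)c(I)c(O)c12 | intermediate
4 | 6-iodo-5,7,4'-tri-O-benzylapigenin, 5,7-bis(benzyloxy)-2-[4-(benzyloxy)phenyl]-6-iodo-4H-chromen-4-one | O=c1cc(-c2ccc(OCc3ccccc3)cc2)oc2cc(OCc3ccccc3)c(I)c(OCc3ccccc3)c12 | intermediate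
5 | 4-(benzyloxy)-3-bromobenzaldehyde | O=Cc1ccc(OCc2ccccc2)c(Br)c1 | starting material
6 | 4-(benzyloxy)-3-(4,4,5,5-tetramethyl-1,3,2-dioxaborolan-2-yl)benzaldehyde | O=Cc1ccc(OCc2ccccc2)c(B2OC(C)(C)C(C)(C)O2)c1 | intermediate
7 | 4-(benzyloxy)-3-{5,7-bis(benzyloxy)-2-[4-(benzyloxy)phenyl]-4-oxo-4H-chromen-6-yl}benzaldehyde | O=Cc1ccc(OCc2ccccc2)c(-c2c(OCc3ccccc3)cc3oc(-c4ccc(OCc5ccccc5)cc4)cc(=O)c3c2OCc2ccccc2)c1 | intermediate
8 | 5-fluororesorcinol, 5-fluorobenzene-1,3-diol | Oc1cc(O)cc(F)c1 | starting material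
9 | 1-(2-fluoro-4,6-dihydroxyphenyl)ethan-1-one | CC(=O)c1c(O)cc(O)cc1F | intermediate
10 | 1-[2,4-bis(benzyloxy)-6-fluorophenyl]ethan-1-one | CC(=O)c1c(F)cc(OCc2ccccc2)cc1OCc1ccccc1 | intermediate
11 | {1-[2,4-bis(benzyloxy)-6-fluorophenyl]ethenyloxy}trimethylsilane | C=C(O[Si](C)(C)C)c1c(F)cc(OCc2ccccc2)cc1OCc1ccccc1 | intermediate
12 | (3S)-1-[2,4-bis(benzyloxy)-6-fluorophenyl]-3-(4-(benzyloxy)-3-{5,7-bis(benzyloxy)-2-[4-(benzyloxy)phenyl]-4-oxo-4H-chromen-6-yl}phenyl)-3-(trichlorosilyloxy)propan-1-one | O=C(C[C@H](O[Si](Cl)(Cl)Cl)c1ccc(OCc2ccccc2)c(-c2c(OCc3ccccc3)cc3oc(-c4ccc(OCc5ccccc5)cc4)cc(=O)c3c2OCc2ccccc2)c1)c1c(F)cc(OCc2ccccc2)cc1OCc1ccccc1 | intermediate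
13 | caesium (1S)-3-[2,4-bis(benzyloxy)-6-fluorophenyl]-1-(4-(benzyloxy)-3-{5,7-bis(benzyloxy)-2-[4-(benzyloxy)phenyl]-4-oxo-4H-chromen-6-yl}phenyl)-3-oxopropan-1-olate | O=C(C[C@H]([O-])c1ccc(OCc2ccccc2)c(-c2c(OCc3ccccc3)cc3oc(-c4ccc(OCc5ccccc5)cc4)cc(=O)c3c2OCc2ccccc2)c1)c1c(F)cc(OCc2ccccc2)cc1OCc1ccccc1.[Cs+] | intermediate
14 | (2S)-5,7-bis(benzyloxy)-2-(4-(benzyloxy)-3-{5,7-bis(benzyloxy)-2-[4-(benzyloxy)phenyl]-4-oxo-4H-chromen-6-yl}phenyl)chroman-4-one | O=C1C[C@@H](c2ccc(OCc3ccccc3)c(-c3c(OCc4ccccc4)cc4oc(-c5ccc(OCc6ccccc6)cc5)cc(=O)c4c3OCc3ccccc3)c2)Oc2cc(OCc3ccccc3)cc(OCc3ccccc3)c21 | intermediate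
15 | (2S)-5,7-dihydroxy-2-{3-[5,7-dihydroxy-2-(4-hydroxyphenyl)-4-oxo-4H-chromen-6-yl]-4-hydroxyphenyl}chroman-4-one | O=C1C[C@@H](c2ccc(O)c(-c3c(O)cc4oc(-c5ccc(O)cc5)cc(=O)c4c3O)c2)Oc2cc(O)cc(O)c21 | target

Total step count: 10. Longest linear sequence: 6 steps (steps 1, 2, 3, 5, 9, 10).

Steps most likely to fail

Step 9. The alkoxide may revert by retro-aldol cleavage before it cyclises, which would erode the enantiopurity set in the aldol stage. The product may also open to the chalcone under the basic fluoride conditions, and the SNAr may be slow on a ring that carries two donor ethers. The fallback uses known chemistry, sets out from aldehyde 7 and returns at 14. Commercial 1-[2,4-bis(benzyloxy)-6-hydroxyphenyl]ethan-1-one is silylated twice (TMSOTf, Et3N, CH2Cl2) to {1-[2,4-bis(benzyloxy)-6-(trimethylsilyloxy)phenyl]ethenyloxy}trimethylsilane F1. The same SiCl4-mediated Mukaiyama aldol with 7 is run with the (R,R)-bisphosphoramide and an aqueous KF/KH2PO4 quench, which also cleaves the aryl silyl ether. It should give (3R)-1-[2,4-bis(benzyloxy)-6-hydroxyphenyl]-3-(4-(benzyloxy)-3-{5,7-bis(benzyloxy)-2-[4-(benzyloxy)phenyl]-4-oxo-4H-chromen-6-yl}phenyl)-3-hydroxypropan-1-one F2, isolated without contact with base. Mitsunobu cyclisation (PPh3, DIAD, toluene, 0 °C) then closes O1–C2 with inversion to give (S)-14.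

Step 5. Oxidative addition and transmetalation may be slow at the doubly ortho-substituted iodide, so that protodeboronation of 6 and hydrodeiodination of 4 take over. The fallback sets out from iodide 3 and boronate 6 and returns at 7, with the coupling moved ahead of the last protection. Iodide 3, whose free chelated 5-OH is a smaller ortho substituent, is coupled with 6 (Pd(OAc)2, SPhos, K3PO4) to 4-(benzyloxy)-3-{7-(benzyloxy)-2-[4-(benzyloxy)phenyl]-5-hydroxy-4-oxo-4H-chromen-6-yl}benzaldehyde F3. Its phenol is then benzylated (BnBr, K2CO3, DMF, 80 °C) to give 7.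

Step 10. Over-reduction may occur, by hydrogenolysis of the benzylic C2–O1 bond to a dihydrochalcone or by saturation of the flavone C2=C3 bond, and debenzylation may stall as partly deprotected material precipitates. The fallback sets out from 14 and returns at 15 by non-reductive Lewis-acid dealkylation (BCl3, pentamethylbenzene as benzyl cation scavenger, CH2Cl2, −78 °C); it makes no new compound F0.

Further compounds
F1 | step 9 | {1-[2,4-bis(benzyloxy)-6-(trimethylsilyloxy)phenyl]ethenyloxy}trimethylsilane | C=C(O[Si](C)(C)C)c1c(O[Si](C)(C)C)cc(OCc2ccccc2)cc1OCc1ccccc1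
F2 | step 9 | (3R)-1-[2,4-bis(benzyloxy)-6-hydroxyphenyl]-3-(4-(benzyloxy)-3-{5,7-bis(benzyloxy)-2-[4-(benzyloxy)phenyl]-4-oxo-4H-chromen-6-yl}phenyl)-3-hydroxypropan-1-one | O=C(C[C@@H](O)c1ccc(OCc2ccccc2)c(-c2c(OCc3ccccc3)cc3oc(-c4ccc(OCc5ccccc5)cc4)cc(=O)c3c2OCc2ccccc2)c1)c1c(O)cc(OCc2ccccc2)cc1OCc1ccccc1
F3 | step 5 | 4-(benzyloxy)-3-{7-(benzyloxy)-2-[4-(benzyloxy)phenyl]-5-hydroxy-4-oxo-4H-chromen-6-yl}benzaldehyde | O=Cc1ccc(OCc2ccccc2)c(-c2c(OCc3ccccc3)cc3oc(-c4ccc(OCc5ccccc5)cc4)cc(=O)c3c2O)c1
F0 | step 10 | none | none
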